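**Plan**

- Retrosynthesis: the O–O bond of the 1,2-dioxane is cut first, which leaves an acyclic 1,4-diol. The chain is then cut at C7–C8 (epoxide plus Grignard reagent), C5=C6 (Wittig), C3–C4 (aldol) and, in the side chain, C9–C10 (Claisen).
- Forward: an aldol builds C1–C5; Wittig olefination, epoxidation and hydride opening give the C6 carbinol as a terminal epoxide; the C8–C14 bromide is joined at C7–C8. The only ring, the dioxane, closes by O–O bond formation, and C1 is then raised to the methyl ester.
- Stereochemistry: C3 and C4 come from a thiazolidinethione syn-aldol and C6 from Sharpless epoxidation of an (E)-allylic alcohol. C10 comes from a kinetically resolved allylic alcohol by chirality transfer in a Johnson–Claisen rearrangement, which also sets the (E)-C11=C12 alkene.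
- Enabling feature: the two ring oxygens sit on C3 (a CH carbinol carbon) and C6 (a fully substituted carbinol carbon), 1,4-related through C4–C5. Both C–O bonds and both stereocentres can therefore be made by alcohol chemistry, and only the O–O bond of the six-membered ring remains to be formed.

Key step: step 20

Remark: locants C1–C14 follow the main chain of the target (C1 ester carbon, C3 and C6 ring carbons, C10 side-chain stereocentre); (R)-4-benzyl-1,3-thiazolidine-2-thione and ethyl 2-(triphenylphosphoranylidene)butanoate are assumed to be purchasable.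

**Route**

Step 1
Reactants: 1 propane-1,3-diol
Product: 2 3-[(triisopropylsilyl)oxy]propan-1-ol
Conditions: iPr3SiCl (1 equiv), imidazole, 1 (4 equiv), CH2Cl2, 0 °C to rt
Reagents that add atoms: chlorotriisopropylsilane, CC(C)[Si](Cl)(C(C)C)C(C)C
Why: Silyl ether formation on a symmetrical diol used in excess should give mainly the mono-ether, and the triisopropylsilyl group is chosen because it resists 1,3-migration to a neighbouring alkoxide and outlasts the later removal of a triethylsilyl ether.

Step 2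
Reactants: 2 3-[(triisopropylsilyl)oxy]propan-1-ol
Product: 3 3-[(triisopropylsilyl)oxy]propanal
Conditions: TEMPO (10 mol%), PhI(OAc)2, CH2Cl2, rt
Reagents that add atoms: none
Why: Oxoammonium-mediated (TEMPO) oxidation of a primary alcohol in a dry solvent should stop at the aldehyde.

Step 3
Reactants: 4 (R)-4-benzyl-1,3-thiazolidine-2-thione; 5 butanoyl chloride
Product: 6 (R)-4-benzyl-3-butanoyl-1,3-thiazolidine-2-thione
Conditions: Et3N, DMAP (cat.), CH2Cl2, 0 °C
Reagents that add atoms: none
Why: N-Acylation of the auxiliary by the acid chloride (nucleophilic acyl substitution) is routine for this class.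

Step 4
Reactants: 6 (R)-4-benzyl-3-butanoyl-1,3-thiazolidine-2-thione; 3 3-[(triisopropylsilyl)oxy]propanal
Product: 8 (R)-4-benzyl-3-[(2R,3S)-2-ethyl-3-hydroxy-5-(triisopropylsilyloxy)pentanoyl]-1,3-thiazolidine-2-thione, via titanium enolate 7 (not isolated)
Conditions: TiCl4, iPr2NEt, N-methylpyrrolidinone, CH2Cl2, 0 °C; then 3, 0 °C
Reagents that add atoms: none
Why: Titanium-mediated syn-aldol addition of an N-acyl thiazolidinethione (Crimmins aldol): the (Z)-enolate 7 should add through a Zimmerman–Traxler chair on the face opposite the benzyl group, so the (R)-auxiliary sets C4 and C3 together as the (2R,3S) syn adduct.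

Step 5
Reactants: 8 aldol adduct
Product: 9 (R)-4-benzyl-3-[(2R,3S)-2-ethyl-3-(triethylsilyloxy)-5-(triisopropylsilyloxy)pentanoyl]-1,3-thiazolidine-2-thione
Conditions: Et3SiOTf, 2,6-lutidine, CH2Cl2, −78 to 0 °C
Reagents that add atoms: triethylsilyl trifluoromethanesulfonate, CC[Si](CC)(CC)OS(=O)(=O)C(F)(F)F
Why: Silylation of the hindered secondary alcohol with a silyl triflate (silyl ether formation) installs a group that can later be removed in the presence of the primary triisopropylsilyl ether.

Step 6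
Reactants: 9 silyl-protected aldol adduct
Product: 10 (2R,3S)-2-ethyl-3-(triethylsilyloxy)-5-(triisopropylsilyloxy)pentanal
Conditions: iBu2AlH, CH2Cl2, −78 °C
Reagents that add atoms: none
Why: Partial reduction of an N-acyl thiazolidinethione by iBu2AlH gives the aldehyde directly through a stable tetrahedral intermediate, releases auxiliary 4 and is not expected to epimerise C4 at −78 °C.

Step 7
Reactants: 10 aldehyde; 11 ethyl 2-(triphenylphosphoranylidene)butanoate
Product: 12 ethyl (2E,4S,5S)-2,4-diethyl-5-(triethylsilyloxy)-7-(triisopropylsilyloxy)hept-2-enoate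
Conditions: toluene, 90 °C
Reagents that add atoms: none
Why: Wittig olefination with an α-substituted stabilised ylide is expected to give the (E)-trisubstituted enoate, and the base-free conditions protect the α-stereocentre and the β-silyloxy group.

Step 8
Reactants: 12 enoate
Product: 13 (2E,4S,5S)-2,4-diethyl-5-(triethylsilyloxy)-7-(triisopropylsilyloxy)hept-2-en-1-ol
Conditions: iBu2AlH, CH2Cl2, −78 to 0 °C
Reagents that add atoms: none
Why: 1,2-Reduction of the conjugated ester by iBu2AlH gives the allylic alcohol without change of alkene geometry.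

Step 9
Reactants: 13 allylic alcohol
Product: 14 [(2S,3S)-2-ethyl-3-[(3S,4S)-4-(triethylsilyloxy)-6-(triisopropylsilyloxy)hexan-3-yl]oxiran-2-yl]methanol
Conditions: Ti(OiPr)4 (10 mol%), L-(+)-diethyl tartrate (12 mol%), t-BuOOH, 4 Å MS, CH2Cl2, −20 °C
Reagents that add atoms: tert-butyl hydroperoxide, CC(C)(C)OO
Why: Sharpless asymmetric epoxidation: with L-(+)-tartrate oxygen is delivered to the face of the (E)-allylic alcohol that gives the (2S,3S)-epoxide, so the C6–O bond is set under reagent control in the sense required for C6 of the target.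

Step 10
Reactants: 14 epoxy alcohol
Product: 15 (2R,4S,5S)-2,4-diethyl-5-(triethylsilyloxy)-7-(triisopropylsilyloxy)heptane-1,2-diol
Conditions: LiAlH4, THF, 0 °C to rt
Reagents that add atoms: none
Why: Hydride opening of a 2,2,3-trisubstituted 2,3-epoxy alcohol (SN2 at the less substituted epoxide carbon C5) should leave the tertiary C6–O bond and its configuration intact and give the 1,2-diol.

Step 11
Reactants: 15 1,2-diol
Product: 17 (R)-2-ethyl-2-[(2S,3S)-2-ethyl-3-(triethylsilyloxy)-5-(triisopropylsilyloxy)pentyl]oxirane, via primary tosylate 16 (not isolated)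
Conditions: NaH, 1-(p-toluenesulfonyl)imidazole, THF, 0 °C to rt
Reagents that add atoms: none
Why: One-flask epoxide formation from a 1,2-diol: the primary alkoxide is sulfonylated selectively to 16 and the tertiary alkoxide closes the oxirane by 3-exo-tet displacement at C7, so the C6 configuration is untouched.

Step 12
Reactants: 18 (E)-pent-2-enal
Product: 19 rac-(E)-hept-4-en-3-ol
Conditions: EtMgBr, THF, −78 to 0 °C
Reagents that add atoms: ethylmagnesium bromide, CC[Mg]Br
Why: 1,2-Addition of a Grignard reagent to the enal gives the racemic (E)-allylic alcohol.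

Step 13
Reactants: 19 rac-(E)-hept-4-en-3-ol
Product: 20 (R,E)-hept-4-en-3-ol
Conditions: Ti(OiPr)4 (10 mol%), L-(+)-diisopropyl tartrate (15 mol%), t-BuOOH (0.6 equiv), 4 Å MS, CH2Cl2, −20 °C
Reagents that add atoms: none
Why: Sharpless kinetic resolution: with L-(+)-tartrate the (S)-enantiomer of an (E)-secondary allylic alcohol is epoxidised much faster, so stopping just past half conversion should leave the (R)-alcohol in high enantiomeric purity.

Step 14
Reactants: 20 (R,E)-hept-4-en-3-ol
Product: 22 ethyl (3R,4E)-3-ethylhept-4-enoate, via ketene acetal 21 (not isolated)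
Conditions: MeC(OEt)3, EtCO2H (cat.), 140 °C, ethanol distilled off
Reagents that add atoms: triethyl orthoacetate, CC(OCC)(OCC)OCC
Why: Johnson–Claisen rearrangement: ketene acetal 21 rearranges through a chair with the carbinol ethyl group equatorial, which transfers the C–O configuration suprafacially to the new C9–C10 bond (C10 R) and forms the C11=C12 alkene as the (E)-isomer.

Step 15
Reactants: 22 ethyl (3R,4E)-3-ethylhept-4-enoate
Product: 23 (3R,4E)-3-ethylhept-4-en-1-ol
Conditions: LiAlH4, Et2O, 0 °C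
Reagents that add atoms: none
Why: LiAlH4 reduction of the ester to the primary alcohol leaves the remote stereocentre and the alkene unaffected.

Step 16
Reactants: 23 (3R,4E)-3-ethylhept-4-en-1-ol
Product: 24 (3R,4E)-1-bromo-3-ethylhept-4-ene
Conditions: CBr4, PPh3, CH2Cl2, 0 °C
Reagents that add atoms: carbon tetrabromide, BrC(Br)(Br)Br
Why: Appel bromination converts the primary alcohol to the bromide under neutral conditions.

Step 17
Reactants: 24 (3R,4E)-1-bromo-3-ethylhept-4-ene; 17 epoxide
Product: 26 (3S,4S,6S,10R,11E)-4,6,10-triethyl-3-(triethylsilyloxy)-1-(triisopropylsilyloxy)tetradec-11-en-6-ol, via Grignard reagent 25 (not isolated)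
Conditions: Mg, THF, rt; then CuI (10 mol%), 17, THF, −30 to 0 °C
Reagents that add atoms: none
Why: Copper-catalysed ring opening of a 2,2-disubstituted epoxide by a primary Grignard reagent occurs by SN2 attack at the CH2 carbon C7, forming C7–C8 and releasing the tertiary C6 alcohol with its configuration unchanged.

Step 18
Reactants: 26 tertiary alcohol
Product: 27 (3S,4S,6S,10R,11E)-4,6,10-triethyl-1-(triisopropylsilyloxy)tetradec-11-ene-3,6-diol
Conditions: PPTS (cat.), MeOH/CH2Cl2, 0 °C to rt
Reagents that add atoms: none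
Why: Acid-catalysed methanolysis (selective desilylation) removes the triethylsilyl ether far faster than the primary triisopropylsilyl ether, freeing the C3 alcohol.

Step 19
Reactants: 28 4-nitrobenzenesulfonyl chloride (two molecules per molecule of product)
Product: 29 bis(4-nitrobenzenesulfonyl) peroxide
Conditions: 28 (2 equiv), H2O2 (30% aq., 1 equiv), K2CO3, EtOH/H2O, −20 °C
Reagents that add atoms: hydrogen peroxide, OO; 4-nitrobenzenesulfonyl chloride (the second molecule of 28), O=[N+]([O-])c1ccc(cc1)S(Cl)(=O)=O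
Why: Double O-sulfonylation of hydrogen peroxide by two molecules of the sulfonyl chloride under cold aqueous carbonate (nucleophilic substitution at sulfur) is the established preparation of bis(arenesulfonyl) peroxides.

Step 20
Reactants: 27 1,4-diol; 29 bis(4-nitrobenzenesulfonyl) peroxide
Product: 32 triisopropyl{2-[(3S,4S,6S)-4,6-diethyl-6-[(4R,5E)-4-ethyloct-5-en-1-yl]-1,2-dioxan-3-yl]ethoxy}silane, via dipotassium dialkoxide 30 (not isolated), via C3 sulfonyl peroxide 31 (not isolated)
Conditions: KH (2.05 equiv), THF, 0 °C; then 29 (1.05 equiv) added slowly as a cold THF suspension at −78 °C, warmed to −40 °C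
Reagents that add atoms: none
Why: Proposed new method: the less hindered secondary C3 alkoxide of 30 attacks a peroxide oxygen of 29 with loss of 4-nitrobenzenesulfonate to give alkyl sulfonyl peroxide 31, and the tertiary C6 alkoxide then attacks the C3-bound oxygen of 31 with loss of a second sulfonate, so the O–O bond is made from the two carbinol oxygens and no reagent atom stays in the product. The closest known reactions are the oxygenation of enolates and amines by arenesulfonyl peroxides and the alkoxylation of organometallic reagents by tert-butyl peresters, both displacements at peroxide oxygen, but an alkoxide has not been used in this way to make a dialkyl peroxide. The 1,2-dioxane closes in a 6-exo-tet mode at oxygen, the breaking O–O bond lying outside the ring and the nucleophile arriving in line with the departing sulfonate. No stereocentre is created and no bond to C3 or C6 is broken, so the configurations set in steps 4 and 9 are carried over unchanged. The step needs site selectivity (secondary before tertiary alkoxide, which steric access and slow addition of 29 at −78 °C should secure) and chemoselectivity for peroxide oxygen over sulfur, the alkene and the silyl ether. Ring closure must also outrun loss of the C3 hydrogen and Criegee-type migration in 31, for which the substrate supplies an internal alkoxide held 1,4 to the electrophilic oxygen and no external base.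

Step 21
Reactants: 32 silyl-protected dioxane
Product: 33 2-[(3S,4S,6S)-4,6-diethyl-6-[(4R,5E)-4-ethyloct-5-en-1-yl]-1,2-dioxan-3-yl]ethan-1-ol
Conditions: HF·pyridine, pyridine, THF, 0 °C to rt
Reagents that add atoms: none
Why: Fluoride-mediated desilylation under buffered, weakly acidic conditions cleaves the Si–O bond without affecting the dialkyl peroxide or the alkene.

Step 22
Reactants: 33 dioxane alcohol
Product: 35 2-[(3S,4S,6S)-4,6-diethyl-6-[(4R,5E)-4-ethyloct-5-en-1-yl]-1,2-dioxan-3-yl]acetic acid, via aldehyde 34 (not isolated)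
Conditions: TEMPO (20 mol%), PhI(OAc)2 (2.2 equiv), MeCN/H2O, rt
Reagents that add atoms: water, O
Why: TEMPO/PhI(OAc)2 oxidation in aqueous acetonitrile carries the primary alcohol through aldehyde 34 and its hydrate to the carboxylic acid under mildly acidic conditions, which avoids base-induced opening of the β-peroxy carbonyl unit and leaves the alkene alone.

Step 23
Reactants: 35 dioxane acid
Product: 36 methyl 2-[(3S,4S,6S)-4,6-diethyl-6-[(4R,5E)-4-ethyloct-5-en-1-yl]-1,2-dioxan-3-yl]acetate
Conditions: Me3SiCHN2, MeOH/toluene, 0 °C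
Reagents that add atoms: (trimethylsilyl)diazomethane, C[Si](C)(C)C=[N+]=[N-]
Why: Esterification of the acid with (trimethylsilyl)diazomethane in methanol is neutral and base-free, so the β-peroxy ester should form without elimination.

**Compound list**

1 | propane-1,3-diol | OCCCO | starting material
2 | 3-[(triisopropylsilyl)oxy]propan-1-ol | OCCCO[Si](C(C)C)(C(C)C)C(C)C | intermediate
3 | 3-[(triisopropylsilyl)oxy]propanal | O=CCCO[Si](C(C)C)(C(C)C)C(C)C | intermediate
4 | (R)-4-benzyl-1,3-thiazolidine-2-thione | S=C1SC[C@@H](Cc2ccccc2)N1 | starting material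
5 | butanoyl chloride | CCCC(=O)Cl | starting material
6 | (R)-4-benzyl-3-butanoyl-1,3-thiazolidine-2-thione | CCCC(=O)N1[C@H](Cc2ccccc2)CSC1=S | intermediate
7 | trichlorotitanium (Z)-enolate of 6 | CC/C=C(\O[Ti](Cl)(Cl)Cl)N1[C@H](Cc2ccccc2)CSC1=S | intermediate
8 | (R)-4-benzyl-3-[(2R,3S)-2-ethyl-3-hydroxy-5-(triisopropylsilyloxy)pentanoyl]-1,3-thiazolidine-2-thione | O=C([C@H](CC)[C@@H](O)CCO[Si](C(C)C)(C(C)C)C(C)C)N1[C@H](Cc2ccccc2)CSC1=S | intermediate
9 | (R)-4-benzyl-3-[(2R,3S)-2-ethyl-3-(triethylsilyloxy)-5-(triisopropylsilyloxy)pentanoyl]-1,3-thiazolidine-2-thione | O=C([C@H](CC)[C@@H](O[Si](CC)(CC)CC)CCO[Si](C(C)C)(C(C)C)C(C)C)N1[C@H](Cc2ccccc2)CSC1=S | intermediate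
10 | (2R,3S)-2-ethyl-3-(triethylsilyloxy)-5-(triisopropylsilyloxy)pentanal | O=C[C@H](CC)[C@@H](O[Si](CC)(CC)CC)CCO[Si](C(C)C)(C(C)C)C(C)C | intermediate
11 | ethyl 2-(triphenylphosphoranylidene)butanoate | CCOC(=O)C(CC)=P(c1ccccc1)(c1ccccc1)c1ccccc1 | starting material
12 | ethyl (2E,4S,5S)-2,4-diethyl-5-(triethylsilyloxy)-7-(triisopropylsilyloxy)hept-2-enoate | CCOC(=O)/C(CC)=C/[C@H](CC)[C@@H](O[Si](CC)(CC)CC)CCO[Si](C(C)C)(C(C)C)C(C)C | intermediate
13 | (2E,4S,5S)-2,4-diethyl-5-(triethylsilyloxy)-7-(triisopropylsilyloxy)hept-2-en-1-ol | OC/C(CC)=C/[C@H](CC)[C@@H](O[Si](CC)(CC)CC)CCO[Si](C(C)C)(C(C)C)C(C)C | intermediate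
14 | [(2S,3S)-2-ethyl-3-[(3S,4S)-4-(triethylsilyloxy)-6-(triisopropylsilyloxy)hexan-3-yl]oxiran-2-yl]methanol | OC[C@]1(CC)O[C@H]1[C@H](CC)[C@@H](O[Si](CC)(CC)CC)CCO[Si](C(C)C)(C(C)C)C(C)C | intermediate
15 | (2R,4S,5S)-2,4-diethyl-5-(triethylsilyloxy)-7-(triisopropylsilyloxy)heptane-1,2-diol | OC[C@@](O)(CC)C[C@H](CC)[C@@H](O[Si](CC)(CC)CC)CCO[Si](C(C)C)(C(C)C)C(C)C | intermediate
16 | (2R,4S,5S)-2,4-diethyl-2-hydroxy-5-(triethylsilyloxy)-7-(triisopropylsilyloxy)heptyl 4-methylbenzenesulfonate | Cc1ccc(cc1)S(=O)(=O)OC[C@@](O)(CC)C[C@H](CC)[C@@H](O[Si](CC)(CC)CC)CCO[Si](C(C)C)(C(C)C)C(C)C | intermediate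
17 | (R)-2-ethyl-2-[(2S,3S)-2-ethyl-3-(triethylsilyloxy)-5-(triisopropylsilyloxy)pentyl]oxirane | CC[C@]1(CO1)C[C@H](CC)[C@@H](O[Si](CC)(CC)CC)CCO[Si](C(C)C)(C(C)C)C(C)C | intermediate
18 | (E)-pent-2-enal | CC/C=C/C=O | starting material
19 | rac-(E)-hept-4-en-3-ol | CC/C=C/C(O)CC | intermediate
20 | (R,E)-hept-4-en-3-ol | CC[C@@H](O)/C=C/CC | intermediate
21 | (R,E)-3-[(1-ethoxyethenyl)oxy]hept-4-ene | C=C(OCC)O[C@H](CC)/C=C/CC | intermediate
22 | ethyl (3R,4E)-3-ethylhept-4-enoate | CC/C=C/[C@H](CC)CC(=O)OCC | intermediate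
23 | (3R,4E)-3-ethylhept-4-en-1-ol | CC/C=C/[C@H](CC)CCO | intermediate
24 | (3R,4E)-1-bromo-3-ethylhept-4-ene | CC/C=C/[C@H](CC)CCBr | intermediate
25 | [(3R,4E)-3-ethylhept-4-en-1-yl]magnesium bromide | CC/C=C/[C@H](CC)CC[Mg]Br | intermediate
26 | (3S,4S,6S,10R,11E)-4,6,10-triethyl-3-(triethylsilyloxy)-1-(triisopropylsilyloxy)tetradec-11-en-6-ol | CC/C=C/[C@H](CC)CCC[C@@](O)(CC)C[C@H](CC)[C@@H](O[Si](CC)(CC)CC)CCO[Si](C(C)C)(C(C)C)C(C)C | intermediate
27 | (3S,4S,6S,10R,11E)-4,6,10-triethyl-1-(triisopropylsilyloxy)tetradec-11-ene-3,6-diol | CC/C=C/[C@H](CC)CCC[C@@](O)(CC)C[C@H](CC)[C@H](CCO[Si](C(C)C)(C(C)C)C(C)C)O | intermediate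
28 | 4-nitrobenzenesulfonyl chloride | O=[N+]([O-])c1ccc(cc1)S(Cl)(=O)=O | starting material
29 | bis(4-nitrobenzenesulfonyl) peroxide | O=[N+]([O-])c1ccc(cc1)S(=O)(=O)OOS(=O)(=O)c1ccc(cc1)[N+](=O)[O-] | intermediate
30 | dipotassium 3,6-dialkoxide of 27 | CC/C=C/[C@H](CC)CCC[C@@]([O-])(CC)C[C@H](CC)[C@H](CCO[Si](C(C)C)(C(C)C)C(C)C)[O-].[K+].[K+] | intermediate
31 | potassium C6-alkoxide of the C3-O (4-nitrobenzenesulfonyl) peroxide of 27 | CC/C=C/[C@H](CC)CCC[C@@]([O-])(CC)C[C@H](CC)[C@H](CCO[Si](C(C)C)(C(C)C)C(C)C)OOS(=O)(=O)c1ccc(cc1)[N+](=O)[O-].[K+] | intermediate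
32 | triisopropyl{2-[(3S,4S,6S)-4,6-diethyl-6-[(4R,5E)-4-ethyloct-5-en-1-yl]-1,2-dioxan-3-yl]ethoxy}silane | CC/C=C/[C@H](CC)CCC[C@@]1(CC)C[C@H](CC)[C@H](CCO[Si](C(C)C)(C(C)C)C(C)C)OO1 | intermediate
33 | 2-[(3S,4S,6S)-4,6-diethyl-6-[(4R,5E)-4-ethyloct-5-en-1-yl]-1,2-dioxan-3-yl]ethan-1-ol | CC/C=C/[C@H](CC)CCC[C@@]1(CC)C[C@H](CC)[C@H](CCO)OO1 | intermediate
34 | 2-[(3S,4S,6S)-4,6-diethyl-6-[(4R,5E)-4-ethyloct-5-en-1-yl]-1,2-dioxan-3-yl]acetaldehyde | CC/C=C/[C@H](CC)CCC[C@@]1(CC)C[C@H](CC)[C@H](CC=O)OO1 | intermediate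
35 | 2-[(3S,4S,6S)-4,6-diethyl-6-[(4R,5E)-4-ethyloct-5-en-1-yl]-1,2-dioxan-3-yl]acetic acid | CC/C=C/[C@H](CC)CCC[C@@]1(CC)C[C@H](CC)[C@H](CC(=O)O)OO1 | intermediate
36 | methyl 2-[(3S,4S,6S)-4,6-diethyl-6-[(4R,5E)-4-ethyloct-5-en-1-yl]-1,2-dioxan-3-yl]acetate | CC/C=C/[C@H](CC)CCC[C@@]1(CC)C[C@H](CC)[C@H](CC(=O)OC)OO1 | target

**Step count**

Total: 23 steps. Longest linear sequence: 16 steps (1, 2, 4–11, 17, 18, 20–23).

**Steps most likely to fail**

1. Step 20 (O–O ring closure).
   - What may go wrong: after the C3 alkoxide is sulfonyloxylated, loss of the C3 hydrogen with expulsion of sulfonate (oxidation to the C3 ketone) or 1,2-migration to oxygen may outpace ring closure. The alkoxides may also attack sulfur instead of peroxide oxygen, or both may be activated.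
   - Fallback (known chemistry, ring closed through the C3–O bond): setting out from allylic alcohol 13, Appel bromination (CBr4, PPh3) gives the allylic bromide F1. Li2CuCl4-catalysed coupling with Grignard reagent 25 at the primary carbon gives the (E)-trisubstituted alkene F2. Methanolysis (PPTS, MeOH) frees the C3 alcohol F3. A Mitsunobu reaction with Zn(OTs)2, PPh3 and diisopropyl azodicarboxylate installs the inverted (3R)-tosylate F4. Mukaiyama–Isayama hydroperoxysilylation (Co(acac)2, O2, Et3SiH) should engage the trisubstituted alkene in preference to the 1,2-disubstituted one; it adds hydrogen at C5 and a triethylsilylperoxy group at C6 without facial control, giving the (6S)-silyl peroxide F5 and its (6R)-epimer F6, which are separated. One equivalent of Bu4NF at 0 °C cleaves the peroxide O–Si bond of F5 faster than the primary silyl ether, and the hydroperoxide F7, as its anion, displaces the tosylate with inversion at C3 (6-exo-tet). This returns to the route at dioxane 32.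

2. Step 10 (hydride opening of the epoxy alcohol).
   - What may go wrong: hydride delivery to C5, which lies between the C4 branch and the quaternary C6, may be slow, so that silyl loss or Lewis-acid-induced epoxide rearrangement competes.
   - Fallback: setting out from allylic alcohol 13, a Mukaiyama hydration (Co(acac)2, PhSiH3, O2, THF) places the hydroxyl at the more substituted alkene carbon C6 by hydrogen-atom transfer to C5 and oxygen trapping of the tertiary radical, with no hydride attack at C5. It has no facial control, so diol 15 forms together with the C6-epimeric diol F8, which is removed by chromatography. The route is rejoined at diol 15.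

3. Step 17 (fragment union at C7–C8).
   - What may go wrong: homocoupling may accompany formation of the Grignard reagent, and the magnesium halide may isomerise the 2,2-disubstituted epoxide to an aldehyde or open it to a bromohydrin before the C–C bond forms.
   - Fallback: setting out from bromide 24, displacement with PhSO2Na in DMF gives the phenyl sulfone F9. Its lithio derivative (n-BuLi, THF, −78 °C, then DMPU, warming) opens epoxide 17 at C7 to give the hydroxy sulfone F10 as a pair of C8 epimers. Reductive desulfonylation with Na(Hg) and Na2HPO4 in MeOH removes the sulfonyl group and returns to the route at tertiary alcohol 26.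

Further compounds
F1 | step 20 | (2E,4S,5S)-1-bromo-2,4-diethyl-5-(triethylsilyloxy)-7-(triisopropylsilyloxy)hept-2-ene | BrC/C(CC)=C/[C@H](CC)[C@@H](O[Si](CC)(CC)CC)CCO[Si](C(C)C)(C(C)C)C(C)C
F2 | step 20 | (3S,4S,5E,10R,11E)-4,6,10-triethyl-3-(triethylsilyloxy)-1-(triisopropylsilyloxy)tetradeca-5,11-diene | CC/C=C/[C@H](CC)CCC/C(CC)=C/[C@H](CC)[C@@H](O[Si](CC)(CC)CC)CCO[Si](C(C)C)(C(C)C)C(C)C
F3 | step 20 | (3S,4S,5E,10R,11E)-4,6,10-triethyl-1-(triisopropylsilyloxy)tetradeca-5,11-dien-3-ol | CC/C=C/[C@H](CC)CCC/C(CC)=C/[C@H](CC)[C@@H](O)CCO[Si](C(C)C)(C(C)C)C(C)C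
F4 | step 20 | (3R,4S,5E,10R,11E)-4,6,10-triethyl-1-(triisopropylsilyloxy)tetradeca-5,11-dien-3-yl 4-methylbenzenesulfonate | CC/C=C/[C@H](CC)CCC/C(CC)=C/[C@H](CC)[C@H](OS(=O)(=O)c1ccc(C)cc1)CCO[Si](C(C)C)(C(C)C)C(C)C
F5 | step 20 | (3R,4S,6S,10R,11E)-4,6,10-triethyl-6-(triethylsilylperoxy)-1-(triisopropylsilyloxy)tetradec-11-en-3-yl 4-methylbenzenesulfonate | CC/C=C/[C@H](CC)CCC[C@@](OO[Si](CC)(CC)CC)(CC)C[C@H](CC)[C@H](OS(=O)(=O)c1ccc(C)cc1)CCO[Si](C(C)C)(C(C)C)C(C)C
F6 | step 20 | (3R,4S,6R,10R,11E)-4,6,10-triethyl-6-(triethylsilylperoxy)-1-(triisopropylsilyloxy)tetradec-11-en-3-yl 4-methylbenzenesulfonate | CC/C=C/[C@H](CC)CCC[C@](OO[Si](CC)(CC)CC)(CC)C[C@H](CC)[C@H](OS(=O)(=O)c1ccc(C)cc1)CCO[Si](C(C)C)(C(C)C)C(C)C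
F7 | step 20 | (3R,4S,6S,10R,11E)-4,6,10-triethyl-6-hydroperoxy-1-(triisopropylsilyloxy)tetradec-11-en-3-yl 4-methylbenzenesulfonate | CC/C=C/[C@H](CC)CCC[C@@](OO)(CC)C[C@H](CC)[C@H](OS(=O)(=O)c1ccc(C)cc1)CCO[Si](C(C)C)(C(C)C)C(C)C
F8 | step 10 | (2S,4S,5S)-2,4-diethyl-5-(triethylsilyloxy)-7-(triisopropylsilyloxy)heptane-1,2-diol | OC[C@](O)(CC)C[C@H](CC)[C@@H](O[Si](CC)(CC)CC)CCO[Si](C(C)C)(C(C)C)C(C)C
F9 | step 17 | [(3R,4E)-3-ethylhept-4-en-1-yl]sulfonylbenzene | CC/C=C/[C@H](CC)CCS(=O)(=O)c1ccccc1
F10 | step 17 | 8-(phenylsulfonyl) derivative of 26, both C8 epimers | CC/C=C/[C@H](CC)CC(S(=O)(=O)c1ccccc1)C[C@@](O)(CC)C[C@H](CC)[C@@H](O[Si](CC)(CC)CC)CCO[Si](C(C)C)(C(C)C)C(C)C
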